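**Retrosynthetic overview**

1. Both esters go on last (C6 first, then C10). The C8=C9/C10–OH unit comes from the β‑epoxide of a C9=C10 alkene by selenide opening and selenoxide elimination; C6–OH and C5–H come from a C5=C6 silyl enol ether.
2. That cyclohepta‑1,4‑diene is disconnected at the C7–C8 bond by a divinylcyclopropane (Cope) rearrangement of a bicyclo[3.1.0]hexane in which C1, C5 and C10 form a temporary three‑membered ring.
3. Enabling feature: in the seven‑membered ring the oxygen‑bearing C6 (next to ring‑fusion C5) and the C8=C9–C10–O unit flank the quaternary C1, so C5–C6 (as an enol ether) and C9–C10 are the two double bonds of a latent cyclohepta‑1,4‑diene whose C7–C8 bond is the σ‑bond made in a [3,3] shift.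
4. The bicyclo[3.1.0]hexane comes from an acyclic α‑diazo‑β‑keto ester (acetoacetate dianion plus a (2E,4E)‑2‑methylhexadienyl bromide) by asymmetric intramolecular cyclopropanation; the isopropyl group is added to the C4 ketone on the convex face before ring expansion.
5. Ring order: five‑membered ring together with the cyclopropane (step 6), then the seven‑membered ring (step 9).

Key step: step 9

Remarks. Daucane numbering is used for all ring atoms: C1 quaternary methyl‑bearing fusion carbon, C2 and C3 the CH2 groups of the five‑membered ring, C4 the isopropyl carbinol, C5 the fusion CH, C6 (aroyloxy), C7 (CH2), C8 (methyl‑bearing), C9, C10 (tigloyloxy). β is the face of C5–H and the three oxygens; α is the face of the C1 methyl and the isopropyl group. Assumption: the sense of induction of the copper bis(oxazoline) catalyst in step 6 cannot be predicted with certainty for this substrate; the ligand antipode that delivers the (1R,5R,6R)‑cyclopropane 9 is used, to be assigned by correlation.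

**Route**

Step 1
Reactants: 1 (E)-but-2-enal; 2 ethyl 2-(triphenylphosphoranylidene)propanoate
Product: 3 ethyl (2E,4E)-2-methylhexa-2,4-dienoate
Conditions: CH2Cl2, 0 °C to rt
Reagents that add atoms: none
Why: Wittig olefination with a stabilised ylide should give the (E)-trisubstituted enoate and leave the (E)-alkene of 1 untouched.

Step 2
Reactants: 3 ethyl (2E,4E)-2-methylhexa-2,4-dienoate
Product: 4 (2E,4E)-2-methylhexa-2,4-dien-1-ol
Conditions: i-Bu2AlH (2.2 equiv), CH2Cl2, −78 to 0 °C; aq. potassium sodium tartrate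
Reagents that add atoms: none
Why: 1,2-reduction of the conjugated ester by the aluminium hydride gives the allylic alcohol without touching the diene geometry.

Step 3
Reactants: 4 (2E,4E)-2-methylhexa-2,4-dien-1-ol
Product: 5 (2E,4E)-1-bromo-2-methylhexa-2,4-diene
Conditions: CBr4, PPh3, CH2Cl2, 0 °C; used at once
Reagents that add atoms: carbon tetrabromide, BrC(Br)(Br)Br
Why: Appel bromination converts the primary allylic alcohol under neutral conditions that should not scramble the (E,E)-diene.

Step 4
Reactants: 6 methyl 3-oxobutanoate; 5 (2E,4E)-1-bromo-2-methylhexa-2,4-diene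
Product: 7 methyl (6E,8E)-6-methyl-3-oxodeca-6,8-dienoate
Conditions: NaH, THF, 0 °C; n-BuLi, 0 °C; then 5, 0 °C to rt; aq. NH4Cl
Reagents that add atoms: none
Why: the acetoacetate dianion is alkylated at its more basic terminal carbon by SN2 attack on the primary allylic bromide, the standard γ-alkylation of acetoacetates.

Step 5
Reactants: 7 methyl (6E,8E)-6-methyl-3-oxodeca-6,8-dienoate
Product: 8 methyl (6E,8E)-2-diazo-6-methyl-3-oxodeca-6,8-dienoate
Conditions: 4-acetamidobenzenesulfonyl azide, Et3N, MeCN, 0 °C to rt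
Reagents that add atoms: 4-acetamidobenzenesulfonyl azide, CC(=O)Nc1ccc(cc1)S(=O)(=O)N=[N+]=[N-]
Why: Regitz diazo transfer to the doubly activated methylene of the β-keto ester.

Step 6
Reactants: 8 methyl (6E,8E)-2-diazo-6-methyl-3-oxodeca-6,8-dienoate
Product: 9 methyl (1R,5R,6R)-5-methyl-2-oxo-6-[(E)-prop-1-enyl]bicyclo[3.1.0]hexane-1-carboxylate
Conditions: [Cu(MeCN)4]PF6 (5 mol %), 2,2'-(propane-2,2-diyl)bis[(4S)-4-tert-butyl-4,5-dihydrooxazole] or its antipode (6 mol %), toluene, 50 °C, slow addition of 8
Reagents that add atoms: none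
Why: catalytic asymmetric intramolecular cyclopropanation of an α-diazo-β-keto ester by a monovalent copper bis(oxazoline) carbenoid; the tether confines attack to the proximal trisubstituted alkene (five-membered ring), the concerted addition keeps the (E)-geometry so that the propenyl group is exo and cis to the ester, and the ligand selects the alkene face and so sets C1, C5 and C10 together.

Step 7
Reactants: 9 methyl (1R,5R,6R)-5-methyl-2-oxo-6-[(E)-prop-1-enyl]bicyclo[3.1.0]hexane-1-carboxylate
Product: 10 methyl (1R,2S,5R,6R)-2-hydroxy-5-methyl-2-(propan-2-yl)-6-[(E)-prop-1-enyl]bicyclo[3.1.0]hexane-1-carboxylate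
Conditions: i-PrMgCl, CeCl3, THF, −78 °C; aq. NH4Cl
Reagents that add atoms: isopropylmagnesium chloride, CC(C)[Mg]Cl
Why: organocerium 1,2-addition suppresses enolisation and β-hydride reduction of the hindered ketone and spares the ester, and attack on the convex face of the bicyclo[3.1.0]hexan-2-one (anti to the cyclopropane) puts the hydroxyl syn to the three-membered ring, which is the C4 configuration of the target relative to C1.

Step 8
Reactants: 10 methyl (1R,2S,5R,6R)-2-hydroxy-5-methyl-2-(propan-2-yl)-6-[(E)-prop-1-enyl]bicyclo[3.1.0]hexane-1-carboxylate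
Product: 12 1-[(1R,2S,5R,6R)-2-hydroxy-5-methyl-2-(propan-2-yl)-6-[(E)-prop-1-enyl]bicyclo[3.1.0]hexan-1-yl]ethan-1-one, via silylmethyl ketone 11 (not isolated)
Conditions: Me3SiCH2Li (3.5 equiv), THF–pentane, −78 to 0 °C; then MeOH, rt; aq. NH4Cl
Reagents that add atoms: (trimethylsilyl)methyllithium, [Li]C[Si](C)(C)C
Why: (trimethylsilyl)methyllithium adds only once to the ester because the α-silyl ketone is enolised as it forms, and methanolysis of the C–Si bond then gives the methyl ketone (ester to methyl ketone conversion through an α-silyl ketone); no stereocentre is touched.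

Step 9
Reactants: 12 1-[(1R,2S,5R,6R)-2-hydroxy-5-methyl-2-(propan-2-yl)-6-[(E)-prop-1-enyl]bicyclo[3.1.0]hexan-1-yl]ethan-1-one
Product: 14 (1R,4S,8R)-4,6-bis(trimethylsilyloxy)dauca-5,9-diene, via bis-silylated divinylcyclopropane 13 (not isolated)
Conditions: Me3SiOTf (3 equiv), Et3N (5 equiv), toluene, 0 °C to rt; then 90–110 °C
Reagents that add atoms: trimethylsilyl trifluoromethanesulfonate, C[Si](C)(C)OS(=O)(=O)C(F)(F)F
Why: Soft enolisation can only engage the acetyl CH3 (C5 is quaternary and C4 is a carbinol, which is silylated at the same time), giving 13, a cis-1-(1-siloxyvinyl)-2-[(E)-propenyl]cyclopropane that should undergo a concerted [3,3]-sigmatropic shift through a boat transition state in which the cyclopropane bond C5–C10 breaks, the C7–C8 bond forms and the π-bonds move to C5=C6 and C9=C10. The closest known reaction type is the divinylcyclopropane–cycloheptadiene rearrangement of silyl enol ethers of cis-2-vinylcyclopropyl ketones. The seven-membered ring is closed by this sigmatropic C7–C8 bond formation, a ring enlargement in which the three cyclopropane carbons and the four alkenyl carbons become the cyclohepta-1,4-diene while the five-membered ring is carried along unchanged. The new stereocentre C8 is set by the (E)-geometry of the propenyl group in the boat transition state (methyl outward, hence trans to the C1 methyl), and C1 and C4 take no part, so the cyclopropane stereochemistry of steps 6 and 7 is handed on to the angular quaternary carbon of the hydroazulene. The step needs the two alkenyl groups cis on the cyclopropane, secured by the bridgehead position of the acetyl group and the exo propenyl group from the (E)-alkene of 8, and it needs the [3,3] shift to outrun homolysis or a homodienyl 1,5-hydrogen shift, for which the release of ring strain and the donor oxygen on C6 are relied upon. The product carries the C6 oxygen as an enol ether and the C9=C10 alkene exactly where the C6 ester and the C8=C9–C10–O unit are developed later.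

Step 10
Reactants: 14 (1R,4S,8R)-4,6-bis(trimethylsilyloxy)dauca-5,9-diene
Product: 15 (1R,4S,5R,8R)-4-hydroxydauc-9-en-6-one
Conditions: Bu4NF, AcOH (1:1), THF, −78 to 0 °C; used at once
Reagents that add atoms: none
Why: buffered fluoride cleaves both silyl groups and the enolate is protonated at C5 under kinetic control from the β-face, the α-face being screened by the C4 isopropyl and C1 methyl groups on both neighbouring carbons, which should give the trans ring fusion; buffering and low temperature are meant to suppress β-elimination, retro-aldol cleavage and C5 epimerisation of the β-hydroxy ketone.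

Step 11
Reactants: 15 (1R,4S,5R,8R)-4-hydroxydauc-9-en-6-one
Product: 16 (1R,4S,5S,6S,8R)-dauc-9-ene-4,6-diol
Conditions: Li, NH3(l), THF, t-BuOH, −78 °C; then NH4Cl
Reagents that add atoms: none
Why: dissolving-metal reduction goes through a ketyl that is protonated to the thermodynamically preferred equatorial alcohol, here the 6β-hydroxyl with C6–H anti to C5–H, whereas hydride reagents would attack the open β-face and give the axial epimer; the isolated alkene is inert.

Step 12
Reactants: 17 4-hydroxybenzoic acid
Product: 19 4-(triisopropylsilyloxy)benzoic acid, via silyl ester 18 (not isolated)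
Conditions: i-Pr3SiCl (2.2 equiv), imidazole, DMF, rt; then K2CO3, MeOH–THF–H2O, rt; citric acid work-up
Reagents that add atoms: triisopropylsilyl chloride, CC(C)[Si](Cl)(C(C)C)C(C)C
Why: exhaustive silylation followed by selective hydrolysis of the labile silyl ester leaves the phenol as a base-tolerant and fluoride-labile silyl ether.

Step 13
Reactants: 16 (1R,4S,5S,6S,8R)-dauc-9-ene-4,6-diol; 19 4-(triisopropylsilyloxy)benzoic acid
Product: 20 (1R,4S,5S,6S,8R)-4-hydroxydauc-9-en-6-yl 4-(triisopropylsilyloxy)benzoate
Conditions: DCC, DMAP, CH2Cl2, rt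
Reagents that add atoms: none
Why: Steglich esterification acylates the secondary C6 hydroxyl while the tertiary C4 hydroxyl is too hindered to react; no stereocentre changes.

Step 14
Reactants: 20 (1R,4S,5S,6S,8R)-4-hydroxydauc-9-en-6-yl 4-(triisopropylsilyloxy)benzoate
Product: 21 (1S,4S,5S,6S,8R,9R,10S)-9,10-epoxy-4-hydroxydaucan-6-yl 4-(triisopropylsilyloxy)benzoate
Conditions: mCPBA, NaHCO3, CH2Cl2, 0 °C
Reagents that add atoms: 3-chloroperoxybenzoic acid, OOC(=O)c1cccc(Cl)c1
Why: Prilezhaev epoxidation of the only alkene should occur on the β-face because the pseudoaxial C1 methyl screens the α-face next to C10 while the C8 methyl is pseudoequatorial, and this fixes the C10 configuration of the target.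

Step 15
Reactants: 21 (1S,4S,5S,6S,8R,9R,10S)-9,10-epoxy-4-hydroxydaucan-6-yl 4-(triisopropylsilyloxy)benzoate
Product: 24 (1S,4S,5S,6S,10R)-4,10-dihydroxydauc-8-en-6-yl 4-(triisopropylsilyloxy)benzoate, via hydroxy selenide 22 (not isolated), via selenoxide 23 (not isolated)
Conditions: (PhSe)2, NaBH4, EtOH, rt to 60 °C; then 30% H2O2, pyridine, THF, 0 °C to rt
Reagents that add atoms: none
Why: epoxide to allylic alcohol transposition by selenide opening and selenoxide syn-elimination: the selenolate attacks with inversion at C9 (the carbon remote from the quaternary centre), and the selenoxide eliminates with the cis C8–H set in step 9 and away from the carbinol carbon, giving C8=C9 and leaving the 10β-hydroxyl.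

Step 16
Reactants: 24 (1S,4S,5S,6S,10R)-4,10-dihydroxydauc-8-en-6-yl 4-(triisopropylsilyloxy)benzoate; 25 (E)-2-methylbut-2-enoyl chloride
Product: 26 (1S,4S,5S,6S,10R)-4-hydroxy-10-[(E)-2-methylbut-2-enoyloxy]dauc-8-en-6-yl 4-(triisopropylsilyloxy)benzoate
Conditions: pyridine, DMAP (cat.), CH2Cl2, 0 °C to rt
Reagents that add atoms: none
Why: DMAP-catalysed acylation of the secondary allylic alcohol with the acid chloride, with pyridine as a base too weak to deconjugate the tigloyl unit through a vinylketene; the tertiary hydroxyl does not react and the (E)-geometry is kept.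

Step 17
Reactants: 26 (1S,4S,5S,6S,10R)-4-hydroxy-10-[(E)-2-methylbut-2-enoyloxy]dauc-8-en-6-yl 4-(triisopropylsilyloxy)benzoate
Product: 27 (1S,4S,5S,6S,10R)-4-hydroxy-10-[(E)-2-methylbut-2-enoyloxy]dauc-8-en-6-yl 4-hydroxybenzoate
Conditions: Bu4NF, AcOH, THF, 0 °C
Reagents that add atoms: none
Why: fluoride cleaves the aryl silyl ether much faster than it attacks the alkyl esters, and acetic acid buffering keeps the phenoxide from triggering acyl transfer, so the phenol is liberated to give the target.

**Compound list**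

1 | (E)-but-2-enal (crotonaldehyde) | C/C=C/C=O | starting material
2 | ethyl 2-(triphenylphosphoranylidene)propanoate | CCOC(=O)C(C)=P(c1ccccc1)(c1ccccc1)c1ccccc1 | starting material
3 | ethyl (2E,4E)-2-methylhexa-2,4-dienoate | CCOC(=O)/C(C)=C/C=C/C | intermediate
4 | (2E,4E)-2-methylhexa-2,4-dien-1-ol | OC/C(C)=C/C=C/C | intermediate
5 | (2E,4E)-1-bromo-2-methylhexa-2,4-diene | BrC/C(C)=C/C=C/C | intermediate
6 | methyl 3-oxobutanoate (methyl acetoacetate) | COC(=O)CC(C)=O | starting material
7 | methyl (6E,8E)-6-methyl-3-oxodeca-6,8-dienoate | COC(=O)CC(=O)CC/C(C)=C/C=C/C | intermediate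
8 | methyl (6E,8E)-2-diazo-6-methyl-3-oxodeca-6,8-dienoate | COC(=O)C(=[N+]=[N-])C(=O)CC/C(C)=C/C=C/C | intermediate
9 | methyl (1R,5R,6R)-5-methyl-2-oxo-6-[(E)-prop-1-enyl]bicyclo[3.1.0]hexane-1-carboxylate (propenyl exo and cis to the ester) | C/C=C/[C@H]1[C@@]2(C(=O)OC)[C@]1(C)CCC2=O | intermediate
10 | methyl (1R,2S,5R,6R)-2-hydroxy-5-methyl-2-(propan-2-yl)-6-[(E)-prop-1-enyl]bicyclo[3.1.0]hexane-1-carboxylate (hydroxyl syn to the cyclopropane) | C/C=C/[C@H]1[C@@]2(C(=O)OC)[C@]1(C)CC[C@]2(O)C(C)C | intermediate
11 | 2-(trimethylsilyl) derivative of ketone 12 (present as its lithium enolate) | C/C=C/[C@H]1[C@@]2(C(=O)C[Si](C)(C)C)[C@]1(C)CC[C@]2(O)C(C)C | intermediate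
12 | 1-[(1R,2S,5R,6R)-2-hydroxy-5-methyl-2-(propan-2-yl)-6-[(E)-prop-1-enyl]bicyclo[3.1.0]hexan-1-yl]ethan-1-one | C/C=C/[C@H]1[C@@]2(C(C)=O)[C@]1(C)CC[C@]2(O)C(C)C | intermediate
13 | trimethylsilyl ether and trimethylsilyl enol ether of 12 (cis-divinylcyclopropane; configuration as in 12) | C/C=C/[C@H]1[C@@]2(C(=C)O[Si](C)(C)C)[C@]1(C)CC[C@]2(O[Si](C)(C)C)C(C)C | intermediate
14 | (1R,4S,8R)-4,6-bis(trimethylsilyloxy)dauca-5,9-diene (C8 methyl trans to C1 methyl) | C1=C[C@H](C)CC(O[Si](C)(C)C)=C2[C@]1(C)CC[C@]2(O[Si](C)(C)C)C(C)C | intermediate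
15 | (1R,4S,5R,8R)-4-hydroxydauc-9-en-6-one (trans-fused) | C1=C[C@H](C)CC(=O)[C@@H]2[C@]1(C)CC[C@]2(O)C(C)C | intermediate
16 | (1R,4S,5S,6S,8R)-dauc-9-ene-4,6-diol | C1=C[C@H](C)C[C@H](O)[C@@H]2[C@]1(C)CC[C@]2(O)C(C)C | intermediate
17 | 4-hydroxybenzoic acid | OC(=O)c1ccc(O)cc1 | starting material
18 | triisopropylsilyl 4-(triisopropylsilyloxy)benzoate | CC(C)[Si](Oc1ccc(cc1)C(=O)O[Si](C(C)C)(C(C)C)C(C)C)(C(C)C)C(C)C | intermediate
19 | 4-(triisopropylsilyloxy)benzoic acid | CC(C)[Si](Oc1ccc(cc1)C(=O)O)(C(C)C)C(C)C | intermediate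
20 | (1R,4S,5S,6S,8R)-4-hydroxydauc-9-en-6-yl 4-(triisopropylsilyloxy)benzoate | C1=C[C@H](C)C[C@H](OC(=O)c3ccc(O[Si](C(C)C)(C(C)C)C(C)C)cc3)[C@@H]2[C@]1(C)CC[C@]2(O)C(C)C | intermediate
21 | (1S,4S,5S,6S,8R,9R,10S)-9,10-epoxy-4-hydroxydaucan-6-yl 4-(triisopropylsilyloxy)benzoate (epoxide on the β-face) | O1[C@@H]2[C@H]1[C@H](C)C[C@H](OC(=O)c4ccc(O[Si](C(C)C)(C(C)C)C(C)C)cc4)[C@@H]3[C@]2(C)CC[C@]3(O)C(C)C | intermediate
22 | (1S,4S,5S,6S,8R,9S,10S)-4,10-dihydroxy-9-(phenylselanyl)daucan-6-yl 4-(triisopropylsilyloxy)benzoate | O[C@@H]1[C@@H]([Se]c5ccccc5)[C@H](C)C[C@H](OC(=O)c3ccc(O[Si](C(C)C)(C(C)C)C(C)C)cc3)[C@@H]2[C@]1(C)CC[C@]2(O)C(C)C | intermediate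
23 | selenoxide of 22 | O[C@@H]1[C@@H]([Se](=O)c5ccccc5)[C@H](C)C[C@H](OC(=O)c3ccc(O[Si](C(C)C)(C(C)C)C(C)C)cc3)[C@@H]2[C@]1(C)CC[C@]2(O)C(C)C | intermediate
24 | (1S,4S,5S,6S,10R)-4,10-dihydroxydauc-8-en-6-yl 4-(triisopropylsilyloxy)benzoate | O[C@@H]1C=C(C)C[C@H](OC(=O)c3ccc(O[Si](C(C)C)(C(C)C)C(C)C)cc3)[C@@H]2[C@]1(C)CC[C@]2(O)C(C)C | intermediate
25 | (E)-2-methylbut-2-enoyl chloride (tigloyl chloride) | C/C=C(\C)C(Cl)=O | starting material
26 | (1S,4S,5S,6S,10R)-4-hydroxy-10-[(E)-2-methylbut-2-enoyloxy]dauc-8-en-6-yl 4-(triisopropylsilyloxy)benzoate | C/C=C(\C)C(=O)O[C@@H]1C=C(C)C[C@H](OC(=O)c3ccc(O[Si](C(C)C)(C(C)C)C(C)C)cc3)[C@@H]2[C@]1(C)CC[C@]2(O)C(C)C | intermediate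
27 | (1S,4S,5S,6S,10R)-4-hydroxy-10-[(E)-2-methylbut-2-enoyloxy]dauc-8-en-6-yl 4-hydroxybenzoate | C/C=C(\C)C(=O)O[C@@H]1C=C(C)C[C@H](OC(=O)c2ccc(O)cc2)[C@@H]2[C@]1(C)CC[C@]2(O)C(C)C | target

**Totals and risks**

Total step count: 17. Longest linear sequence: 16 steps (steps 1–11 and 13–17; step 12 is a one-step side branch).

Steps most likely to fail:

1. Step 9 (key step). The boat transition state is crowded: the C1 methyl lies under the two converging termini and the siloxy group abuts the substituents on C4. The [3,3] shift may therefore be slow, and homolytic opening of the cyclopropane or a homodienyl 1,5-hydrogen shift from the cis methyl may compete at the temperature required. Fallback, setting out from 12 and returning at 15 (steps 9 and 10 replaced): a charge-accelerated variant without silicon. Treatment of 12 with KN(SiMe3)2 (2.2 equiv) and 18-crown-6 in THF at −78 to 0 °C gives the dipotassium alkoxide enolate of 12 F1, whose electron-rich enolate arm should form the same C7–C8 bond at lower temperature to give the rearranged dipotassium alkoxide enolate F2; quenching at −78 °C with AcOH gives 15.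

2. Step 6. Facial discrimination by the chiral copper carbenoid (an acceptor/acceptor carbenoid adding to a trisubstituted dienyl alkene) may be insufficient, giving material of low enantiomeric purity. Fallback, setting out from 5 and returning at 12: a covalent auxiliary with separation of diastereomers. The dianion of commercial (1R,2S,5R)-menthyl 3-oxobutanoate is alkylated with 5 to give the menthyl keto ester F3, diazo transfer gives the diazo ester F4, and cyclopropanation with achiral Rh2(OAc)4 gives two diastereomeric bicyclic esters from which the menthyl analogue of 9 F5 is separated by crystallisation or chromatography. Organocerium addition as in step 7 gives the menthyl analogue of 10 F6, and Me3SiCH2Li then MeOH as in step 8 gives 12 with release of menthol.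

3. Step 11. The strongly basic medium may epimerise C5 of the trans-fused β-hydroxy ketone or cleave it by retro-aldol fragmentation before the ketyl forms, or protonation of the ketyl may not favour the equatorial alcohol strongly enough. Fallback, setting out from 15 and returning at 20 (steps 11 and 13 replaced): kinetic hydride reduction followed by inversion. NaBH4 with CeCl3·7H2O in MeOH at −78 °C should attack the open β-face to give the axial 6-epi diol F7; Mitsunobu esterification of F7 with acid 19 (PPh3, diisopropyl azodicarboxylate, toluene, 0 °C to rt) inverts C6 and gives ester 20 directly.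

**Further compounds**

F1 | step 9 | dipotassium alkoxide enolate of 12 | C/C=C/[C@H]1[C@@]2(C(=C)[O-])[C@]1(C)CC[C@]2([O-])C(C)C.[K+].[K+]
F2 | step 9 | dipotassium alkoxide enolate of 15 | C1=C[C@H](C)CC([O-])=C2[C@]1(C)CC[C@]2([O-])C(C)C.[K+].[K+]
F3 | step 6 | (1R,2S,5R)-5-methyl-2-(propan-2-yl)cyclohexyl (6E,8E)-6-methyl-3-oxodeca-6,8-dienoate | C/C=C/C=C(\C)CCC(=O)CC(=O)O[C@@H]1C[C@H](C)CC[C@H]1C(C)C
F4 | step 6 | (1R,2S,5R)-5-methyl-2-(propan-2-yl)cyclohexyl (6E,8E)-2-diazo-6-methyl-3-oxodeca-6,8-dienoate | C/C=C/C=C(\C)CCC(=O)C(=[N+]=[N-])C(=O)O[C@@H]1C[C@H](C)CC[C@H]1C(C)C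
F5 | step 6 | (1R,2S,5R)-5-methyl-2-(propan-2-yl)cyclohexyl (1R,5R,6R)-5-methyl-2-oxo-6-[(E)-prop-1-enyl]bicyclo[3.1.0]hexane-1-carboxylate | C/C=C/[C@H]1[C@@]2(C(=O)O[C@@H]3C[C@H](C)CC[C@H]3C(C)C)[C@]1(C)CCC2=O
F6 | step 6 | (1R,2S,5R)-5-methyl-2-(propan-2-yl)cyclohexyl (1R,2S,5R,6R)-2-hydroxy-5-methyl-2-(propan-2-yl)-6-[(E)-prop-1-enyl]bicyclo[3.1.0]hexane-1-carboxylate | C/C=C/[C@H]1[C@@]2(C(=O)O[C@@H]3C[C@H](C)CC[C@H]3C(C)C)[C@]1(C)CC[C@]2(O)C(C)C
F7 | step 11 | (1R,4S,5S,6R,8R)-dauc-9-ene-4,6-diol (6-epimer of 16) | C1=C[C@H](C)C[C@@H](O)[C@@H]2[C@]1(C)CC[C@]2(O)C(C)C
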